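The numbers are assumed; no experiment stands behind them.

We start from an easy step: one turn of the catalyst is a row of waits, and waits in a row add.

    reagent + free catalyst → catalyst intermediate A (k1 = 5000 M⁻¹ min⁻¹)
    starting material + catalyst intermediate A → catalyst intermediate B (k2 = 11000 M⁻¹ min⁻¹)
    catalyst intermediate B → catalyst intermediate C (k3 = 828 min⁻¹)
    catalyst intermediate C → free catalyst + product (k4 = 11600 min⁻¹)
    reagent + catalyst intermediate A ⇌ idle complex, settled at all times (K5 = 19 M⁻¹)

all flasks: starting material 0.066 M; free catalyst 33 µM; time 6.0 min
- east: reagent 0.0150 M
- south: reagent 0.0300 M
- north: reagent 0.0600 M
- north-west: reagent 0.120 M
- north-east: reagent 0.250 M

* amount of product at the end, in percent of the starting material charged for east, south, north, north-west, north-east, in this order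
* how that number moves from the first to the last of them (rises, then falls / falls all the way / falls, then rises / hardly changes / rises all the way)

- "hardly changes" means that all values lie within two and a half points (for a concentration: within two and a half percent of the largest)
- run time (east): 6.0 min

Take east, whose reagent charge of 0.0150 M is smaller than its 0.066 M of starting material, so the reagent is the limiting reagent there. Let r be the fraction of the reagent charge still left and s the same fraction for the starting material.

First we keep the capture step alone, with the whole catalyst free. Then r decays as a pseudo-first-order lag with half-life 4.2 min, and over the run:

exponent = 0.990, r = 37.2 %, product = 14.3 % of the starting material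

Now we add the next three steps. At the start in east a turn waits 0.800 s for capture, 0.0826 s for the starting material and 0.0776 s in the last two steps. The catalyst stands free for the capture share of the turn, so the exponent shrinks by that share, which we hold at its start value over the whole run:

share = 0.833, product = 12.8 %

Last comes the idle complex. Its balance puts 0.28 of it beside each catalyst intermediate A in east at the start, which adds an idle wait of 0.0236 s:

share = 0.813, product = 12.6 %

East loses little this way, because the idle wait is far shorter than the capture wait. But with starting material held fixed, the capture wait shrinks as reagent grows, while the idle wait grows with it. We call the balance charge the reagent concentration at which, with starting material at its charge, the two waits are equal: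

0.0874 M = square root of (11000 M⁻¹ min⁻¹ × 0.066 M) / (5000 M⁻¹ min⁻¹ × 19 M⁻¹)

idle complex / free catalyst = idle wait / capture wait = (r × reagent charge / balance charge)² / s

With starting material held at its charge, the sum of the two waits stops falling and starts rising at the balance charge. So we commit to a row that rises, then falls, with its top near the charges of north and north-west, which lie on either side. We give no heights there.

The forecast gives 13.1 %, 23.3 %, 34.5 %, 36 % and 27.1 %, a row that rises, then falls. Its ground for the fall is plain: “At high reagent, the idle complex holds catalyst back.” For east, our 12.6 % stands lower than its 13.1 %.

The simulation gives 13.1 %, 23.3 %, 34.4 %, 36.0 % and 27.1 %, a row that rises, then falls. Read off these points, the row turns at 0.092 M, which is 1.05 balance charges. The north-east flask is our second case, charged with 2.86 balance charges. At its end it keeps 93 % of its reagent and 73 % of its starting material, so the rule gives idle complex over free catalyst as 9.67, and at that moment north-east holds, of the catalyst charged, 67.3 % as idle complex against 6.96 % as free catalyst.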